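## Retrosynthetic overview

1. The target comes from acetylation of the 3α-alcohol and Mitsunobu etherification of isofraxidin with a 9-epi-drim-7-ene-3α,11-diol.
2. The C9–C11 bond, the axial C9 centre and the C7=C8 alkene come from a [2,3]-Wittig–Still rearrangement of a 7α-(stannylmethoxy)-Δ8 decalin (C7–O chirality passed to C9–C).
3. The 7α-allylic alcohol comes from Wharton transposition of a 7α,8α-epoxy-9-ketone; the axial 3α-OH comes from a bulky hydride.
4. Ring A is closed (C3–C4) by hydrogen-atom-transfer radical cyclisation of the isopropenyl group onto an aldehyde.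
5. Ring B is bought as (R)-carvone (C5), with C10 set by methylation then allylation. Rings: B bought, A made in step 4, coumarin bought.

Convention and assumption (one line): drimane numbering is used for the decalin (C1–C10; C11 = CH2O on C9, C12 = CH3 on C8, C13/C14 = CH3 on C4, C15 = CH3 on C10), α = face opposite the C10 methyl, and tributyl(iodomethyl)stannane and isofraxidin are taken as purchasable.

## Route

Step 1
Reactants: 1 (R)-carvone
Product: 3 (5R,6S)-2,6-dimethyl-5-(prop-1-en-2-yl)cyclohex-2-en-1-one (trans-6-methylcarvone; minor C6 epimer carried along), via lithium dienolate 2 (not isolated)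
Conditions: LiN(i-Pr)2 (commercial solution, 1.1 equiv), THF, −78 °C; MeI (1.5 equiv), −78 → 0 °C
Reagents that add atoms: iodomethane CI
Why: Kinetic deprotonation at the α′-CH2 gives the cross-conjugated lithium dienolate, whose C-methylation (enolate alkylation) gives 6-methylcarvone; the new C6 centre is flattened again in step 2, so its ratio does not matter.

Step 2
Reactants: 3 trans-6-methylcarvone
Product: 5 (5S,6S)-2,6-dimethyl-6-(prop-2-en-1-yl)-5-(prop-1-en-2-yl)cyclohex-2-en-1-one, via lithium enolate 4 (not isolated)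
Conditions: LiN(i-Pr)2 (1.2 equiv), THF, −78 → 0 °C; DMPU, allyl bromide (2 equiv), −78 °C → rt
Reagents that add atoms: allyl bromide C=CCBr
Why: Second enolate alkylation: the tetrasubstituted enolate is allylated anti to the neighbouring isopropenyl group (held pseudoaxial by allylic strain against the enolate methyl), giving the quaternary centre (later C10) with allyl trans and methyl cis to isopropenyl, i.e. the future trans ring fusion with 10β-CH3.

Step 3
Reactants: 5 6-allyl-6-methylcarvone
Product: 6 3-[(1S,6S)-1,3-dimethyl-2-oxo-6-(prop-1-en-2-yl)cyclohex-3-en-1-yl]propanal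
Conditions: PdCl2(PhCN)2 (12 mol %), CuCl2·2H2O (12 mol %), AgNO2 (6 mol %), O2 (1 atm), t-BuOH/MeNO2 15:1, rt
Reagents that add atoms: dioxygen O=O
Why: Nitrite-modified, aldehyde-selective (anti-Markovnikov) Wacker oxidation, which works best for allyl groups on α-quaternary carbonyl carbons; the 1,1-disubstituted and the conjugated trisubstituted alkenes do not react and no stereocentre is touched.

Step 4
Reactants: 6 keto aldehyde
Product: 7 (5S,10S)-3-hydroxy-11-nordrim-7-en-9-one (trans-decalin; both C3 epimers)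
Conditions: Fe(acac)3 (20 mol %), PhSiH3 (2.5 equiv), EtOH (0.02 M), 60 °C
Reagents that add atoms: none
Why: Iron-hydride hydrogen-atom transfer (Mukaiyama-type MHAT) to the isopropenyl CH2 gives the tertiary C4 radical, which adds 6-exo to the aldehyde carbon and closes ring A (C3–C4 bond, gem-dimethyl made from the alkene); the trans fusion is already fixed by C5 and C10, and the new C3 carbinol centre is removed in step 5.

Step 5
Reactants: 7 hydroxy enone
Product: 8 (5S,10S)-11-nordrim-7-ene-3,9-dione
Conditions: Dess–Martin periodinane (1.3 equiv), CH2Cl2, rt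
Reagents that add atoms: none
Why: Dess–Martin oxidation of the secondary alcohol converges both C3 epimers on one ketone without touching the enone.

Step 6
Reactants: 8 enedione
Product: 9 (5S,7R,8R,10S)-7α,8α-epoxy-11-nordrimane-3,9-dione
Conditions: 30% aq. H2O2 (3 equiv), NaOH (0.5 equiv), MeOH, 0 °C → rt
Reagents that add atoms: hydrogen peroxide OO
Why: Weitz–Scheffer nucleophilic epoxidation: hydroperoxide adds axially to C7 from the α face (anti to the β-oriented C5–C4 bond, as in carvone itself, and away from the axial C10 methyl) and the enolate closes the 7α,8α-epoxide; the saturated C3 ketone is not an acceptor.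

Step 7
Reactants: 9 epoxy dione
Product: 10 (3R,5S,7R,8R,10S)-7α,8α-epoxy-3α-hydroxy-11-nordriman-9-one
Conditions: LiBH(s-Bu)3 (L-Selectride, 1.1 equiv), THF, −78 °C; then H2O
Reagents that add atoms: none
Why: Bulky trialkylborohydride reduction: hydride enters the C3 carbonyl equatorially and gives the axial 3α-alcohol, while the C9 carbonyl, flanked by two fully substituted carbons, is not reached at −78 °C.

Step 8
Reactants: 10 epoxy ketol
Product: 12 (3R,5R,7R,10R)-11-nordrim-8-ene-3α,7α-diol, via C9 hydrazone 11 (not isolated)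
Conditions: N2H4·H2O (5 equiv), AcOH (0.5 equiv), MeOH, 0 °C → rt
Reagents that add atoms: none
Why: Wharton transposition: the epoxy hydrazone opens to the vinyl diazene and loses N2, moving the oxygen function to C7 and the alkene to C8=C9; the C7–O bond is never broken, so the 7α configuration from step 6 is kept.

Step 9
Reactants: 12 allylic diol
Product: 13 (3R,5R,7R,10R)-7α-[(tributylstannyl)methoxy]-11-nordrim-8-en-3α-ol
Conditions: KH (1.1 equiv), THF, 0 °C; Bu3SnCH2I (1.05 equiv), 0 °C → rt
Reagents that add atoms: tributyl(iodomethyl)stannane CCCC[Sn](CCCC)(CCCC)CI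
Why: Williamson O-alkylation with the Still reagent; the allylic 7-alkoxide is far more accessible than the axial 3-alkoxide next to the gem-dimethyl carbon, so one equivalent goes to O7.

Step 10
Reactants: 13 stannylmethyl ether
Product: 15 (3R,5R,9R,10S)-9-epi-drim-7-ene-3α,11-diol (CH2OH axial on the α face of C9), via lithiomethyl ether dianion 14 (not isolated)
Conditions: n-BuLi (2.5 equiv), THF, −78 °C, 30 min; then H2O
Reagents that add atoms: none
Why: Tin–lithium exchange gives the α-alkoxymethyllithium, which undergoes the [2,3]-Wittig–Still sigmatropic rearrangement; the shift is suprafacial, so the pseudoaxial 7α-oxygen hands the CH2O carbon to the α face of C9, forming the C9–C11 bond with 9β-H and moving the alkene to C7=C8.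

Step 11
Reactants: 15 9-epi-drim-7-ene-3α,11-diol; 16 isofraxidin (7-hydroxy-6,8-dimethoxy-2H-chromen-2-one)
Product: 17 7-{[(3R,5R,9R,10S)-3α-hydroxy-9-epi-drim-7-en-11-yl]oxy}-6,8-dimethoxy-2H-chromen-2-one
Conditions: PPh3 (1.5 equiv), diisopropyl azodicarboxylate (1.5 equiv), THF, 0 °C → rt
Reagents that add atoms: none
Why: Mitsunobu etherification: the acidic coumarin 7-OH displaces the oxyphosphonium of the primary C11 alcohol by SN2 at a non-stereogenic CH2, and the hindered axial 3α-OH is not activated.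

Step 12
Reactants: 17 hydroxy ether
Product: 18 7-{[(3R,5R,9R,10S)-3α-acetoxy-9-epi-drim-7-en-11-yl]oxy}-6,8-dimethoxy-2H-chromen-2-one (CNP0285931.3)
Conditions: Ac2O (3 equiv), DMAP (0.1 equiv), pyridine, rt
Reagents that add atoms: acetic anhydride CC(=O)OC(C)=O
Why: DMAP-catalysed O-acylation of the secondary alcohol with retention at C3; the aryl ether, lactone and alkene are inert.

## Compound list

1 | (R)-carvone, (5R)-2-methyl-5-(prop-1-en-2-yl)cyclohex-2-en-1-one | O=C1C(C)=CC[C@@H](C(C)=C)C1 | starting material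
2 | lithium (3R)-6-methyl-3-(prop-1-en-2-yl)cyclohexa-1,5-dien-1-olate | [Li]OC1=C[C@H](C(C)=C)CC=C1C | intermediate
3 | (5R,6S)-2,6-dimethyl-5-(prop-1-en-2-yl)cyclohex-2-en-1-one (major epimer) | O=C1C(C)=CC[C@@H](C(C)=C)[C@@H]1C | intermediate
4 | lithium (3S)-2,6-dimethyl-3-(prop-1-en-2-yl)cyclohexa-1,5-dien-1-olate | [Li]OC1=C(C)[C@H](C(C)=C)CC=C1C | intermediate
5 | (5S,6S)-2,6-dimethyl-6-(prop-2-en-1-yl)-5-(prop-1-en-2-yl)cyclohex-2-en-1-one | O=C1C(C)=CC[C@@H](C(C)=C)[C@]1(C)CC=C | intermediate
6 | 3-[(1S,6S)-1,3-dimethyl-2-oxo-6-(prop-1-en-2-yl)cyclohex-3-en-1-yl]propanal | O=C1C(C)=CC[C@@H](C(C)=C)[C@]1(C)CCC=O | intermediate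
7 | (5S,10S)-3-hydroxy-11-nordrim-7-en-9-one (C3 epimers) | O=C1C(C)=CC[C@H]2C(C)(C)C(O)CC[C@]12C | intermediate
8 | (5S,10S)-11-nordrim-7-ene-3,9-dione | O=C1C(C)=CC[C@H]2C(C)(C)C(=O)CC[C@]12C | intermediate
9 | (5S,7R,8R,10S)-7α,8α-epoxy-11-nordrimane-3,9-dione | O=C1[C@]2(C)O[C@@H]2C[C@H]3C(C)(C)C(=O)CC[C@]13C | intermediate
10 | (3R,5S,7R,8R,10S)-7α,8α-epoxy-3α-hydroxy-11-nordriman-9-one | O=C1[C@]2(C)O[C@@H]2C[C@H]3C(C)(C)[C@H](O)CC[C@]13C | intermediate
11 | C9 hydrazone of 10 | NN=C1[C@]2(C)O[C@@H]2C[C@H]3C(C)(C)[C@H](O)CC[C@]13C | intermediate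
12 | (3R,5R,7R,10R)-11-nordrim-8-ene-3α,7α-diol | C1=C(C)[C@H](O)C[C@H]2C(C)(C)[C@H](O)CC[C@]12C | intermediate
13 | (3R,5R,7R,10R)-7α-[(tributylstannyl)methoxy]-11-nordrim-8-en-3α-ol | C1=C(C)[C@H](OC[Sn](CCCC)(CCCC)CCCC)C[C@H]2C(C)(C)[C@H](O)CC[C@]12C | intermediate
14 | lithium 7α-(lithiomethoxy)-11-nordrim-8-en-3α-olate | C1=C(C)[C@H](OC[Li])C[C@H]2C(C)(C)[C@H](O[Li])CC[C@]12C | intermediate
15 | (3R,5R,9R,10S)-9-epi-drim-7-ene-3α,11-diol | OC[C@@H]1C(C)=CC[C@H]2C(C)(C)[C@H](O)CC[C@]12C | intermediate
16 | isofraxidin, 7-hydroxy-6,8-dimethoxy-2H-chromen-2-one | COc1cc2ccc(=O)oc2c(OC)c1O | starting material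
17 | 7-{[(3R,5R,9R,10S)-3α-hydroxy-9-epi-drim-7-en-11-yl]oxy}-6,8-dimethoxy-2H-chromen-2-one | COc1cc2ccc(=O)oc2c(OC)c1OC[C@@H]1C(C)=CC[C@H]2C(C)(C)[C@H](O)CC[C@]12C | intermediate
18 | 7-{[(3R,5R,9R,10S)-3α-acetoxy-9-epi-drim-7-en-11-yl]oxy}-6,8-dimethoxy-2H-chromen-2-one | COc1cc2ccc(=O)oc2c(OC)c1OC[C@@H]1C(C)=CC[C@H]2C(C)(C)[C@H](OC(C)=O)CC[C@]12C | target

## Step count and risks

Total step count: 12. Longest linear sequence: 12 steps (1 → 18); isofraxidin 16 is used as bought.

Three steps most likely to fail: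

Step 4 (radical ring closure onto the aldehyde). The tertiary radical may be reduced before it cyclises, or the alkoxy radical may fragment back. The fallback sets out from 6: iodine in aqueous ammonia (THF, rt) turns the aldehyde into 3-[(1S,6S)-1,3-dimethyl-2-oxo-6-(prop-1-en-2-yl)cyclohex-3-en-1-yl]propanenitrile F1. The same Fe(acac)3/PhSiH3/EtOH hydrogen-atom transfer then closes ring A onto the nitrile carbon, giving (5S,10S)-3-imino-11-nordrim-7-en-9-one F2. Work-up with 1 M HCl hydrolyses the ketimine to dione 8, where the route is rejoined; compound 7 and step 5 are skipped.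

Step 9 (alkylation of O7 beside the free 3-OH). Bis-alkylation or poor conversion would spoil the Still precursor. The fallback sets out from 12 and moves the one-carbon unit by a different [2,3] shift: heating with N,N-dimethylformamide dimethyl acetal (xylene, 150 °C) generates the allyloxy(dimethylamino)carbene at O7. It rearranges suprafacially to (3R,5R,9R,10S)-3α-hydroxy-N,N-dimethyl-9-epi-drim-7-en-11-amide F3; the 3-OH only forms a labile mixed acetal that is lost on aqueous work-up. LiEt3BH (THF, 0 °C → rt) then reduces the tertiary amide to the primary alcohol, rejoining the route at 15 and bypassing 13, 14 and step 10.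

Step 11 (Mitsunobu between a β-branched primary alcohol and a di-ortho-substituted phenol). Conversion may be low. The fallback sets out from 15: Tf2O (1.05 equiv) and 2,6-lutidine in CH2Cl2 at −78 °C sulfonylate only the primary hydroxyl, giving [(3R,5R,9R,10S)-3α-hydroxy-9-epi-drim-7-en-11-yl] trifluoromethanesulfonate F4. Isofraxidin 16 with Cs2CO3 in DMF (0 °C → rt) then displaces the triflate by SN2, rejoining the route at 17.

Further compounds
F1 | step 4 | 3-[(1S,6S)-1,3-dimethyl-2-oxo-6-(prop-1-en-2-yl)cyclohex-3-en-1-yl]propanenitrile | O=C1C(C)=CC[C@@H](C(C)=C)[C@]1(C)CCC#N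
F2 | step 4 | (5S,10S)-3-imino-11-nordrim-7-en-9-one | O=C1C(C)=CC[C@H]2C(C)(C)C(=N)CC[C@]12C
F3 | step 9 | (3R,5R,9R,10S)-3α-hydroxy-N,N-dimethyl-9-epi-drim-7-en-11-amide | CN(C)C(=O)[C@@H]1C(C)=CC[C@H]2C(C)(C)[C@H](O)CC[C@]12C
F4 | step 11 | [(3R,5R,9R,10S)-3α-hydroxy-9-epi-drim-7-en-11-yl] trifluoromethanesulfonate | O=S(=O)(OC[C@@H]1C(C)=CC[C@H]2C(C)(C)[C@H](O)CC[C@]12C)C(F)(F)F
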